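**Retrosynthetic overview**
- The last bonds are the ring B–O–ring C ether (CuI coupling of ring C phenol 16 with ring A–B bromide 23) and thirteen O–alkyl bonds (BBr3).
- The route rests on ring C: C1–C5 each carry an oxygen and C6 is the only C–H. C1–C4 are the four carbons of a squarate and C5–C6 are the two carbons of a 1-methoxyvinyl group.
- Ring C is the only ring made. Thermal ring expansion of cyclobutenone 13 forms the C1–C6 bond and leaves the C1 oxygen as the one free OH.
- 13 comes from mixed aryl isopropyl squarate 9 (ring D–E phenol 5 plus ester chloride 8) by 1-methoxyvinyllithium addition and O-methylation.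
- Rings A, B, D and E are bought as arenes; both outer diaryl ethers come from Chan–Lam coupling on syringaldehyde followed by Dakin oxidation.

Key step: step 7

Remark on numbering: rings are lettered A (2,4,6-trihydroxyphenoxy end) to E (3,4,5-trihydroxyphenoxy end). Ring C is numbered from C1 (carries the ring B oxygen) through C2 (carries the ring D oxygen) to C6 (the C–H).
Remark on the four-carbon unit: it is taken from squaric acid through its dichloride, because an aryloxide does not productively replace an alkoxide of a dialkyl squarate (the aryloxide is the better leaving group).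

**Step 1**
Reactants: 1 syringaldehyde; 2 3,4,5-trimethoxyphenylboronic acid
Product: 3 3,5-dimethoxy-4-(3,4,5-trimethoxyphenoxy)benzaldehyde
Conditions: Cu(OAc)2 (2 equiv), pyridine (5 equiv), 4 Å MS, CH2Cl2, rt
Reagents that add atoms: none
Why: Chan–Lam coupling: the aryl group passes from boron to divalent copper and C–O reductive elimination from a trivalent copper aryl phenoxide forms the diaryl ether at room temperature, which accepts a phenol flanked by two methoxy groups, leaves the aldehyde alone, and benefits from the para-formyl group making this phenol less prone to copper-mediated oxidation.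

**Step 2**
Reactants: 3 3,5-dimethoxy-4-(3,4,5-trimethoxyphenoxy)benzaldehyde
Product: 5 3,5-dimethoxy-4-(3,4,5-trimethoxyphenoxy)phenol (ring D–E phenol), via aryl formate 4 (not isolated)
Conditions: mCPBA, CH2Cl2, 0 °C → rt; then K2CO3, MeOH, rt
Reagents that add atoms: 3-chloroperoxybenzoic acid (mCPBA), OOC(=O)c1cccc(Cl)c1
Why: Dakin oxidation in its Baeyer–Villiger form: the peracid adds to the aldehyde, the electron-rich aryl group (para-aryloxy) migrates to oxygen to give formate 4, and methanolysis releases a phenol whose OH lies between two unsubstituted positions.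

**Step 3**
Reactants: 6 squaric acid
Product: 7 3,4-dichlorocyclobut-3-ene-1,2-dione (squaric acid dichloride)
Conditions: (COCl)2 (2.2 equiv), DMF (cat.), 1,2-dichloroethane, 50 °C
Reagents that add atoms: oxalyl chloride, ClC(=O)C(=O)Cl
Why: DMF-catalysed (Vilsmeier-type) chlorination turns both vinylogous carboxylic acid OH groups into vinylogous acid chlorides, the standard way to this dichloride.

**Step 4**
Reactants: 7 3,4-dichlorocyclobut-3-ene-1,2-dione
Product: 8 3-chloro-4-(propan-2-yloxy)cyclobut-3-ene-1,2-dione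
Conditions: i-PrOH (1.0 equiv), Et2O, 0 °C → rt, N2 sweep
Reagents that add atoms: propan-2-ol, CC(C)O
Why: Addition–elimination at a vinylogous acid chloride: one equivalent of alcohol replaces one chloride, and the product, now a vinylogous ester, is less electrophilic than 7, so the second chloride should remain.

**Step 5**
Reactants: 8 3-chloro-4-(propan-2-yloxy)cyclobut-3-ene-1,2-dione; 5 ring D–E phenol
Product: 9 3-[3,5-dimethoxy-4-(3,4,5-trimethoxyphenoxy)phenoxy]-4-(propan-2-yloxy)cyclobut-3-ene-1,2-dione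
Conditions: i-Pr2NEt (1.1 equiv), CH2Cl2, −20 → 0 °C
Reagents that add atoms: none
Why: Addition–elimination of the phenoxide at the remaining vinylogous acid chloride carbon; chloride leaves far more readily than isopropoxide, so the mixed aryl isopropyl squarate should form without ester exchange.

**Step 6**
Reactants: 9 mixed aryl isopropyl squarate; 10 methyl vinyl ether
Product: 13 racemic 2-[3,5-dimethoxy-4-(3,4,5-trimethoxyphenoxy)phenoxy]-4-methoxy-4-(1-methoxyethenyl)-3-(propan-2-yloxy)cyclobut-2-en-1-one, via 1-methoxyvinyllithium 11 (not isolated), via lithium alkoxide 12 (not isolated)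
Conditions: 10 (1.3 equiv), t-BuLi (1.1 equiv), THF, −78 → 0 °C; cannulate into 9, THF, −78 °C; MeOTf (2 equiv), −78 → 0 °C; aq. NaHCO3; Et3N-deactivated silica
Reagents that add atoms: methyl trifluoromethanesulfonate, COS(=O)(=O)C(F)(F)F
Why: 1,2-Addition of an organolithium to a squarate carbonyl followed by O-methylation of the alkoxide in the same flask; the carbonyl conjugated through the ring C=C to the aryloxy oxygen (the weaker donor) is the more electrophilic, so the nucleophile should add next to the isopropoxy-bearing carbon and leave the vinylogous isopropyl ester carbonyl, and the new quaternary stereocenter forms as a racemate, which does not matter because it becomes sp2 in step 7.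

**Step 7**
Reactants: 13 racemic 4-methoxy-4-(1-methoxyethenyl)cyclobutenone
Product: 16 2-[3,5-dimethoxy-4-(3,4,5-trimethoxyphenoxy)phenoxy]-4,5-dimethoxy-3-(propan-2-yloxy)phenol (ring C–D–E phenol), via dienylketene 14 (not isolated), via cyclohexadienone 15 (not isolated)
Conditions: PhMe (0.01 M, degassed), 110 °C, Ar
Reagents that add atoms: none
Why: Heating cleaves the bond between the carbonyl carbon and the quaternary carbon of the cyclobutenone in a conrotatory 4π electrocyclic opening to dienylketene 14, whose ketene carbon (future C1) bonds to the CH2 terminus of the methoxyvinyl group (future C6) in a disrotatory 6π electrocyclisation that closes six-membered ring C as dienone 15, and enolisation gives phenol 16. The closest known reaction is the Moore rearrangement of squarate-derived 4-alkenyl-4-alkoxycyclobutenones to highly oxygenated phenols. No stereocenter is formed, and the single stereocenter of racemic 13 becomes sp2. The step needs torquoselectivity in the ring opening: the 4-methoxy donor should rotate outward, which turns the methoxyvinyl group inward and gives the (Z)-dienylketene, the only geometry in which the two termini can bond. The oxygen pattern is carried in from 13 and not decided here: the aryloxy group sits on the carbon next to the ketene carbon, then follow isopropoxy, methoxy and methoxy, and the ketene oxygen ends as the only free OH, on C1 beside the C6–H. High dilution in degassed toluene is chosen to limit ketene dimerisation and oxidation of the electron-rich phenol.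

**Step 8**
Reactants: 17 1-bromo-2,3-dimethoxybenzene
Product: 19 (3-bromo-4,5-dimethoxyphenyl)boronic acid, via pinacol boronate 18 (not isolated)
Conditions: B2pin2 (0.55 equiv), [Ir(OMe)(cod)]2 (1 mol %), dtbpy (2 mol %), THF, 80 °C; then NaIO4, aq. HCl, THF/H2O, rt
Reagents that add atoms: bis(pinacolato)diboron, CC1(C)OB(OC1(C)C)B1OC(C)(C)C(C)(C)O1; water, O
Why: Iridium-catalysed aromatic C–H borylation is sterically governed and should go to C5 of 17, the only C–H with no ortho substituent, without touching the C–Br bond, and periodate then cleaves the pinacol ester oxidatively to the free boronic acid.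

**Step 9**
Reactants: 19 (3-bromo-4,5-dimethoxyphenyl)boronic acid; 1 syringaldehyde
Product: 20 4-(3-bromo-4,5-dimethoxyphenoxy)-3,5-dimethoxybenzaldehyde
Conditions: Cu(OAc)2 (2 equiv), pyridine (5 equiv), 4 Å MS, CH2Cl2, rt
Reagents that add atoms: none
Why: Chan–Lam coupling as in step 1; divalent copper at room temperature does not insert into the aryl C–Br bond, so the bromide needed for step 12 is carried through.

**Step 10**
Reactants: 20 4-(3-bromo-4,5-dimethoxyphenoxy)-3,5-dimethoxybenzaldehyde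
Product: 22 4-(3-bromo-4,5-dimethoxyphenoxy)-3,5-dimethoxyphenol, via aryl formate 21 (not isolated)
Conditions: mCPBA, CH2Cl2, 0 °C → rt; then K2CO3, MeOH, rt
Reagents that add atoms: 3-chloroperoxybenzoic acid (mCPBA), OOC(=O)c1cccc(Cl)c1
Why: Dakin oxidation (Baeyer–Villiger aryl migration, then formate methanolysis) as in step 2; the aryl bromide and the diaryl ether are inert to the peracid.

**Step 11**
Reactants: 22 4-(3-bromo-4,5-dimethoxyphenoxy)-3,5-dimethoxyphenol
Product: 23 1-bromo-2,3-dimethoxy-5-(2,4,6-trimethoxyphenoxy)benzene (ring A–B bromide)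
Conditions: MeI, K2CO3, DMF, rt
Reagents that add atoms: iodomethane, CI
Why: Williamson ether synthesis on an unhindered phenoxide; capping this OH leaves 16 as the only phenol present in step 12.

**Step 12**
Reactants: 16 ring C–D–E phenol; 23 ring A–B bromide
Product: 24 2-[3,5-dimethoxy-4-(3,4,5-trimethoxyphenoxy)phenoxy]-1-[2,3-dimethoxy-5-(2,4,6-trimethoxyphenoxy)phenoxy]-4,5-dimethoxy-3-(propan-2-yloxy)benzene
Conditions: CuI (20 mol %), N,N-dimethylglycine·HCl (60 mol %), Cs2CO3 (2 equiv), 1,4-dioxane, 100 °C, Ar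
Reagents that add atoms: none
Why: Ullmann-type diaryl ether synthesis: the amino acid ligand keeps monovalent copper in solution and lets the copper phenoxide of 16 add oxidatively to the C–Br bond of 23, and each partner carries only one ortho substituent at the reacting position.

**Step 13**
Reactants: 24 fully alkylated pentamer
Product: 25 4-[3,5-dihydroxy-4-(3,4,5-trihydroxyphenoxy)phenoxy]-5-[2,3-dihydroxy-5-(2,4,6-trihydroxyphenoxy)phenoxy]benzene-1,2,3-triol (CNP0228612.0)
Conditions: BBr3 (26 equiv), CH2Cl2, −78 °C → rt, Ar; then MeOH, 0 °C; H2O; work-up under Ar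
Reagents that add atoms: none
Why: Lewis acid ether cleavage: boron coordinates each alkyl aryl ether oxygen and bromide removes the methyl or isopropyl group at its sp3 carbon, whereas the four diaryl ether links offer no sp3 carbon and should stay, and hydrolysis sets the thirteen OH groups free.

**Compound list**
1 | syringaldehyde (4-hydroxy-3,5-dimethoxybenzaldehyde) | COc1cc(C=O)cc(OC)c1O | starting material
2 | 3,4,5-trimethoxyphenylboronic acid | COc1cc(B(O)O)cc(OC)c1OC | starting material
3 | 3,5-dimethoxy-4-(3,4,5-trimethoxyphenoxy)benzaldehyde | COc1cc(C=O)cc(OC)c1Oc1cc(OC)c(OC)c(OC)c1 | intermediate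
4 | 3,5-dimethoxy-4-(3,4,5-trimethoxyphenoxy)phenyl formate | O=COc1cc(OC)c(Oc2cc(OC)c(OC)c(OC)c2)c(OC)c1 | intermediate
5 | 3,5-dimethoxy-4-(3,4,5-trimethoxyphenoxy)phenol | Oc1cc(OC)c(Oc2cc(OC)c(OC)c(OC)c2)c(OC)c1 | intermediate
6 | squaric acid (3,4-dihydroxycyclobut-3-ene-1,2-dione) | OC1=C(O)C(=O)C1=O | starting material
7 | 3,4-dichlorocyclobut-3-ene-1,2-dione | ClC1=C(Cl)C(=O)C1=O | intermediate
8 | 3-chloro-4-(propan-2-yloxy)cyclobut-3-ene-1,2-dione | CC(C)OC1=C(Cl)C(=O)C1=O | intermediate
9 | 3-[3,5-dimethoxy-4-(3,4,5-trimethoxyphenoxy)phenoxy]-4-(propan-2-yloxy)cyclobut-3-ene-1,2-dione | CC(C)OC1=C(Oc2cc(OC)c(Oc3cc(OC)c(OC)c(OC)c3)c(OC)c2)C(=O)C1=O | intermediate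
10 | methyl vinyl ether | COC=C | starting material
11 | 1-methoxyvinyllithium | [Li]C(=C)OC | intermediate
12 | racemic lithium 3-[3,5-dimethoxy-4-(3,4,5-trimethoxyphenoxy)phenoxy]-1-(1-methoxyethenyl)-4-oxo-2-(propan-2-yloxy)cyclobut-2-en-1-olate | [Li+].COC(=C)C1([O-])C(OC(C)C)=C(Oc2cc(OC)c(Oc3cc(OC)c(OC)c(OC)c3)c(OC)c2)C1=O | intermediate
13 | racemic 2-[3,5-dimethoxy-4-(3,4,5-trimethoxyphenoxy)phenoxy]-4-methoxy-4-(1-methoxyethenyl)-3-(propan-2-yloxy)cyclobut-2-en-1-one | COC(=C)C1(OC)C(OC(C)C)=C(Oc2cc(OC)c(Oc3cc(OC)c(OC)c(OC)c3)c(OC)c2)C1=O | intermediate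
14 | (3Z)-2-[3,5-dimethoxy-4-(3,4,5-trimethoxyphenoxy)phenoxy]-4,5-dimethoxy-3-(propan-2-yloxy)hexa-1,3,5-trien-1-one (dienylketene) | C=C(OC)/C(OC)=C(OC(C)C)\C(Oc1cc(OC)c(Oc2cc(OC)c(OC)c(OC)c2)c(OC)c1)=C=O | intermediate
15 | 2-[3,5-dimethoxy-4-(3,4,5-trimethoxyphenoxy)phenoxy]-4,5-dimethoxy-3-(propan-2-yloxy)cyclohexa-2,4-dien-1-one | O=C1CC(OC)=C(OC)C(OC(C)C)=C1Oc1cc(OC)c(Oc2cc(OC)c(OC)c(OC)c2)c(OC)c1 | intermediate
16 | 2-[3,5-dimethoxy-4-(3,4,5-trimethoxyphenoxy)phenoxy]-4,5-dimethoxy-3-(propan-2-yloxy)phenol | Oc1cc(OC)c(OC)c(OC(C)C)c1Oc1cc(OC)c(Oc2cc(OC)c(OC)c(OC)c2)c(OC)c1 | intermediate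
17 | 1-bromo-2,3-dimethoxybenzene | COc1cccc(Br)c1OC | starting material
18 | 2-(3-bromo-4,5-dimethoxyphenyl)-4,4,5,5-tetramethyl-1,3,2-dioxaborolane | COc1cc(B2OC(C)(C)C(C)(C)O2)cc(Br)c1OC | intermediate
19 | (3-bromo-4,5-dimethoxyphenyl)boronic acid | COc1cc(B(O)O)cc(Br)c1OC | intermediate
20 | 4-(3-bromo-4,5-dimethoxyphenoxy)-3,5-dimethoxybenzaldehyde | COc1cc(C=O)cc(OC)c1Oc1cc(OC)c(OC)c(Br)c1 | intermediate
21 | 4-(3-bromo-4,5-dimethoxyphenoxy)-3,5-dimethoxyphenyl formate | O=COc1cc(OC)c(Oc2cc(OC)c(OC)c(Br)c2)c(OC)c1 | intermediate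
22 | 4-(3-bromo-4,5-dimethoxyphenoxy)-3,5-dimethoxyphenol | Oc1cc(OC)c(Oc2cc(OC)c(OC)c(Br)c2)c(OC)c1 | intermediate
23 | 1-bromo-2,3-dimethoxy-5-(2,4,6-trimethoxyphenoxy)benzene | COc1cc(OC)c(Oc2cc(OC)c(OC)c(Br)c2)c(OC)c1 | intermediate
24 | 2-[3,5-dimethoxy-4-(3,4,5-trimethoxyphenoxy)phenoxy]-1-[2,3-dimethoxy-5-(2,4,6-trimethoxyphenoxy)phenoxy]-4,5-dimethoxy-3-(propan-2-yloxy)benzene | COc1cc(OC)c(Oc2cc(OC)c(OC)c(Oc3cc(OC)c(OC)c(OC(C)C)c3Oc3cc(OC)c(Oc4cc(OC)c(OC)c(OC)c4)c(OC)c3)c2)c(OC)c1 | intermediate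
25 | 4-[3,5-dihydroxy-4-(3,4,5-trihydroxyphenoxy)phenoxy]-5-[2,3-dihydroxy-5-(2,4,6-trihydroxyphenoxy)phenoxy]benzene-1,2,3-triol | Oc1cc(O)c(Oc2cc(O)c(O)c(Oc3cc(O)c(O)c(O)c3Oc3cc(O)c(Oc4cc(O)c(O)c(O)c4)c(O)c3)c2)c(O)c1 | target

**Totals**
Total step count: 13.
Longest linear sequence: 7 steps (1, 2, 5, 6, 7, 12, 13 from syringaldehyde; equally 3, 4, 5, 6, 7, 12, 13 from squaric acid).

**Steps most likely to fail**

Step 7 (ring expansion). The dienylketene may be consumed before it closes: the electron-rich ring D beside the ketene carbon could attack it, the ketene could dimerise or be trapped by traces of water, or the enol ether could hydrolyse before the ring opens. The fallback builds ring C from an arene and sets out from phenol 5. Ullmann-type coupling of 5 with commercial 2-bromo-3,4,5-trimethoxybenzaldehyde (CuI, N,N-dimethylglycine·HCl, Cs2CO3, dioxane, 100 °C; the ortho-formyl group assists) should give 2-[3,5-dimethoxy-4-(3,4,5-trimethoxyphenoxy)phenoxy]-3,4,5-trimethoxybenzaldehyde F1. Dakin oxidation (mCPBA, then K2CO3/MeOH) should lead through 2-[3,5-dimethoxy-4-(3,4,5-trimethoxyphenoxy)phenoxy]-3,4,5-trimethoxyphenyl formate F2 to 2-[3,5-dimethoxy-4-(3,4,5-trimethoxyphenoxy)phenoxy]-3,4,5-trimethoxyphenol F3. Coupling of F3 with bromide 23 under the conditions of step 12 should give 2-[3,5-dimethoxy-4-(3,4,5-trimethoxyphenoxy)phenoxy]-1-[2,3-dimethoxy-5-(2,4,6-trimethoxyphenoxy)phenoxy]-3,4,5-trimethoxybenzene F4, and BBr3 as in step 13 brings the route back at target 25.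

Step 6 (organolithium addition). The donor difference between aryloxy and isopropoxy is modest, so the two carbonyl groups may be poorly discriminated, and the organolithium may displace the aryloxy group instead of adding to a carbonyl. The fallback fixes the regiochemistry by substitution after the addition and sets out from dichloride 7. With two equivalents of phenol 5 and i-Pr2NEt, 7 should give the symmetrical 3,4-bis[3,5-dimethoxy-4-(3,4,5-trimethoxyphenoxy)phenoxy]cyclobut-3-ene-1,2-dione F5, whose two carbonyl groups are equivalent. Addition of 11 at −78 °C should give racemic lithium 2,3-bis[3,5-dimethoxy-4-(3,4,5-trimethoxyphenoxy)phenoxy]-1-(1-methoxyethenyl)-4-oxocyclobut-2-en-1-olate F6, and MeOTf then gives racemic 2,3-bis[3,5-dimethoxy-4-(3,4,5-trimethoxyphenoxy)phenoxy]-4-methoxy-4-(1-methoxyethenyl)cyclobut-2-en-1-one F7. In F7 only the aryloxy group on the carbon β to the carbonyl is a vinylogous aryl ester. Conjugate addition–elimination with i-PrOH and catalytic i-PrONa at 0 °C should replace that group alone, returning one equivalent of 5 and rejoining the route at 13.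

Step 12 (copper-catalysed etherification). Oxidative addition to the electron-rich, ortho-methoxylated bromide may be slow, and the crowded phenoxide of 16 may couple sluggishly, so protodebromination of 23 or oxidation of 16 could win. The fallback reverses the roles of the partners and sets out from bromide 23. Bromine–lithium exchange (n-BuLi, THF, −78 °C) should give [2,3-dimethoxy-5-(2,4,6-trimethoxyphenoxy)phenyl]lithium F8. Quenching with B(OMe)3 and aqueous acid should give [2,3-dimethoxy-5-(2,4,6-trimethoxyphenoxy)phenyl]boronic acid F9. Chan–Lam coupling of F9 with phenol 16 (Cu(OAc)2, pyridine, 4 Å MS, CH2Cl2, rt) forms the same C–O bond at room temperature and rejoins the route at 24.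

**Further compounds**
F1 | step 7 | 2-[3,5-dimethoxy-4-(3,4,5-trimethoxyphenoxy)phenoxy]-3,4,5-trimethoxybenzaldehyde | O=Cc1cc(OC)c(OC)c(OC)c1Oc1cc(OC)c(Oc2cc(OC)c(OC)c(OC)c2)c(OC)c1
F2 | step 7 | 2-[3,5-dimethoxy-4-(3,4,5-trimethoxyphenoxy)phenoxy]-3,4,5-trimethoxyphenyl formate | O=COc1cc(OC)c(OC)c(OC)c1Oc1cc(OC)c(Oc2cc(OC)c(OC)c(OC)c2)c(OC)c1
F3 | step 7 | 2-[3,5-dimethoxy-4-(3,4,5-trimethoxyphenoxy)phenoxy]-3,4,5-trimethoxyphenol | Oc1cc(OC)c(OC)c(OC)c1Oc1cc(OC)c(Oc2cc(OC)c(OC)c(OC)c2)c(OC)c1
F4 | step 7 | 2-[3,5-dimethoxy-4-(3,4,5-trimethoxyphenoxy)phenoxy]-1-[2,3-dimethoxy-5-(2,4,6-trimethoxyphenoxy)phenoxy]-3,4,5-trimethoxybenzene | COc1cc(OC)c(Oc2cc(OC)c(OC)c(Oc3cc(OC)c(OC)c(OC)c3Oc3cc(OC)c(Oc4cc(OC)c(OC)c(OC)c4)c(OC)c3)c2)c(OC)c1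
F5 | step 6 | 3,4-bis[3,5-dimethoxy-4-(3,4,5-trimethoxyphenoxy)phenoxy]cyclobut-3-ene-1,2-dione | O=C1C(=O)C(Oc2cc(OC)c(Oc3cc(OC)c(OC)c(OC)c3)c(OC)c2)=C1Oc1cc(OC)c(Oc2cc(OC)c(OC)c(OC)c2)c(OC)c1
F6 | step 6 | racemic lithium 2,3-bis[3,5-dimethoxy-4-(3,4,5-trimethoxyphenoxy)phenoxy]-1-(1-methoxyethenyl)-4-oxocyclobut-2-en-1-olate | [Li+].COC(=C)C1([O-])C(Oc2cc(OC)c(Oc3cc(OC)c(OC)c(OC)c3)c(OC)c2)=C(Oc2cc(OC)c(Oc3cc(OC)c(OC)c(OC)c3)c(OC)c2)C1=O
F7 | step 6 | racemic 2,3-bis[3,5-dimethoxy-4-(3,4,5-trimethoxyphenoxy)phenoxy]-4-methoxy-4-(1-methoxyethenyl)cyclobut-2-en-1-one | COC(=C)C1(OC)C(Oc2cc(OC)c(Oc3cc(OC)c(OC)c(OC)c3)c(OC)c2)=C(Oc2cc(OC)c(Oc3cc(OC)c(OC)c(OC)c3)c(OC)c2)C1=O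
F8 | step 12 | [2,3-dimethoxy-5-(2,4,6-trimethoxyphenoxy)phenyl]lithium | COc1cc(OC)c(Oc2cc(OC)c(OC)c([Li])c2)c(OC)c1
F9 | step 12 | [2,3-dimethoxy-5-(2,4,6-trimethoxyphenoxy)phenyl]boronic acid | COc1cc(OC)c(Oc2cc(OC)c(OC)c(B(O)O)c2)c(OC)c1
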